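Everything rests on building ring D – the benzene ring that is the B ring of the apigenin unit, D1 bonded to C2 of that unit's pyranone and D4 to the ether oxygen – around an oxygen that already sits on the future C6 of ring A of the 7-methoxyflavone unit, between the C5 and C7 oxygens. Because ring D is merely 1,4-disubstituted, an inverse-demand Diels–Alder reaction of methyl coumalate with the ethynyl ether of the crowded phenol, followed by loss of CO2, gives the para-aryloxybenzoate in one operation and no hindered C–O arylation is needed. The precursor is a terminal aryl ynol ether flanked by two methoxy groups and carrying a para benzyloxy group.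

Key step: step 5

Remark: 4-(benzyloxy)benzoyl chloride 15 is taken as a purchased building block; bridged lactone 11 forms as a racemate and is drawn as one enantiomer.

Step 1
Reactants: 1 2,6-dimethoxy-1,4-benzoquinone
Product: 2 2,6-dimethoxybenzene-1,4-diol
Conditions: Na2S2O4, H2O/EtOAc, rt, N2
Reagents that add atoms: none
Why: Dithionite reduction of a 1,4-benzoquinone to its hydroquinone is a fast two-electron reduction that touches nothing else, and 2 is kept under nitrogen because it re-oxidises in air.

Step 2
Reactants: 2 2,6-dimethoxybenzene-1,4-diol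
Product: 3 4-(benzyloxy)-2,6-dimethoxyphenol
Conditions: BnBr (1.0 equiv), K2CO3 (1.1 equiv), degassed DMF, 0 °C to rt, N2
Reagents that add atoms: benzyl bromide, BrCc1ccccc1
Why: Williamson ether synthesis in which the O4 hydroxyl, meta to both methoxy groups, is the more acidic and sterically open one, whereas the O1 hydroxyl is flanked by two methoxy groups, so one equivalent of benzyl bromide with a mild base should benzylate O4.

Step 3
Reactants: 3 4-(benzyloxy)-2,6-dimethoxyphenol; 4 trichloroethylene
Product: 6 5-(benzyloxy)-2-{[(E)-1,2-dichloroethenyl]oxy}-1,3-dimethoxybenzene, via dichloroacetylene 5 (not isolated)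
Conditions: K2CO3, DMF, 70 °C, N2
Reagents that add atoms: none
Why: Base-induced loss of HCl from 4 gives dichloroacetylene 5, to which the phenoxide adds with anti protonation to give the (E)-1,2-dichlorovinyl ether, a known route to aryl dichlorovinyl ethers in which the small two-carbon electrophile is indifferent to the two ortho methoxy groups.

Step 4
Reactants: 6 5-(benzyloxy)-2-{[(E)-1,2-dichloroethenyl]oxy}-1,3-dimethoxybenzene
Product: 9 5-(benzyloxy)-2-(ethynyloxy)-1,3-dimethoxybenzene, via chloroalkynyl ether 7 (not isolated), via lithium aryloxyacetylide 8 (not isolated)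
Conditions: n-BuLi (2.2 equiv), Et2O, −78 to −40 °C; then H2O, −78 to 0 °C; rapid filtration through basic alumina, used the same day
Reagents that add atoms: none
Why: Dehydrochlorination by n-BuLi gives chloroalkynyl ether 7, chlorine–lithium exchange with the second equivalent gives acetylide 8 and protonation gives the terminal ynol ether (the standard dichlorovinyl ether route to ynol ethers), while at −78 °C neither the benzyl ether nor the ring positions are metalated.

Step 5
Reactants: 9 5-(benzyloxy)-2-(ethynyloxy)-1,3-dimethoxybenzene; 10 methyl coumalate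
Product: 12 methyl 4-[4-(benzyloxy)-2,6-dimethoxyphenoxy]benzoate, via bridged lactone 11 (not isolated)
Conditions: 9 (1.3 equiv), PhMe, 100 °C, sealed tube, Ar
Reagents that add atoms: none
Why: The electron-poor diene of 10 (pyrone C3 to C6) and the electron-rich alkyne of 9 combine in an inverse-electron-demand (4+2) cycloaddition to bridged lactone 11, which at the same temperature expels CO2 by retro-(4+2) and so delivers the benzene ring with no oxidation step. The closest known reaction type is the Diels–Alder/decarboxylation of methyl coumalate with enol ethers, ketene acetals, ynamines and other electron-rich alkynes to para-substituted benzoates. Ring D is closed by intermolecular cycloaddition, the D2–D3 bond (pyrone C6 to the terminal alkyne carbon) and the D4–D5 bond (pyrone C3 to the oxygen-bearing alkyne carbon) forming in one event, and is then aromatised by cycloreversion. No stereocentre remains, because the two bridgehead centres of 11 become sp2 carbons when CO2 leaves. The only selectivity needed is regiochemical: the nucleophilic terminal carbon of the ynol ether must bond to pyrone C6, the electrophilic position β to the ester, which places the aryloxy group para to the ester carbon. The two ortho methoxy groups twist the aryl ring out of conjugation with the ether oxygen, so its lone pair feeds the alkyne, and an aryl ynol ether has no β-hydrogen for the retro-ene loss of ketene that limits alkyl ynol ethers on heating.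

Step 6
Reactants: 12 methyl 4-[4-(benzyloxy)-2,6-dimethoxyphenoxy]benzoate
Product: 13 methyl 4-(4-hydroxy-2,6-dimethoxyphenoxy)benzoate
Conditions: H2 (1 atm), 10% Pd/C, EtOAc/MeOH, rt
Reagents that add atoms: none
Why: Hydrogenolysis of an aryl benzyl ether over Pd/C is neutral and leaves the diaryl ether, the methyl ester and the methyl ethers untouched.

Step 7
Reactants: 13 methyl 4-(4-hydroxy-2,6-dimethoxyphenoxy)benzoate
Product: 14 methyl 4-(3-acetyl-4-hydroxy-2,6-dimethoxyphenoxy)benzoate
Conditions: AcOH, BF3·OEt2, 85 °C; then aq NaOAc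
Reagents that add atoms: acetic acid, CC(=O)O
Why: Friedel–Crafts C-acetylation mediated by BF3 goes ortho to the free phenol on the trioxygenated ring, whose two open positions are equivalent by symmetry, while the ester-bearing ring D is deactivated, just as 3,4,5-trimethoxyphenol is acetylated at the corresponding position under these conditions.

Step 8
Reactants: 14 methyl 4-(3-acetyl-4-hydroxy-2,6-dimethoxyphenoxy)benzoate; 15 4-(benzyloxy)benzoyl chloride
Product: 16 methyl 4-(3-{3-[4-(benzyloxy)phenyl]-3-oxopropanoyl}-4-hydroxy-2,6-dimethoxyphenoxy)benzoate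
Conditions: LiN(SiMe3)2 (3.2 equiv), THF, −78 °C; then 15 (1.05 equiv), −78 to −20 °C; then AcOH
Reagents that add atoms: none
Why: C-aroylation of the doubly lithiated o-hydroxyacetophenone with an aroyl chloride (the one-flask variant of the Baker–Venkataraman sequence) gives the 1,3-diketone directly, because the acid chloride reacts at −78 °C long before the enolate could attack the methyl benzoate and the third equivalent of base stores the product as its enolate.

Step 9
Reactants: 16 methyl 4-(3-{3-[4-(benzyloxy)phenyl]-3-oxopropanoyl}-4-hydroxy-2,6-dimethoxyphenoxy)benzoate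
Product: 17 methyl 4-({2-[4-(benzyloxy)phenyl]-5,7-dimethoxy-4-oxo-4H-chromen-6-yl}oxy)benzoate
Conditions: TsOH·H2O (cat.), PhMe, 90 °C
Reagents that add atoms: none
Why: Acid-catalysed cyclodehydration of an o-hydroxyaryl 1,3-diketone, the closing stage of the Baker–Venkataraman flavone synthesis, can only engage the single free phenol, so the 5,7-dimethoxy-6-aryloxy pattern is fixed, and catalytic TsOH in toluene spares the benzyl ether and the methyl ester.

Step 10
Reactants: 18 2',4',6'-trihydroxyacetophenone
Product: 19 1-[2,4-bis(benzyloxy)-6-hydroxyphenyl]ethan-1-one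
Conditions: BnBr (2.05 equiv), K2CO3, DMF, rt
Reagents that add atoms: benzyl bromide, BrCc1ccccc1
Why: Williamson benzylation takes the para hydroxyl and one ortho hydroxyl, while the remaining ortho hydroxyl is locked in a hydrogen bond to the ketone and stays free for the later ring closure.

Step 11
Reactants: 17 methyl 4-({2-[4-(benzyloxy)phenyl]-5,7-dimethoxy-4-oxo-4H-chromen-6-yl}oxy)benzoate; 19 1-[2,4-bis(benzyloxy)-6-hydroxyphenyl]ethan-1-one
Product: 20 1-[2,4-bis(benzyloxy)-6-hydroxyphenyl]-3-[4-({2-[4-(benzyloxy)phenyl]-5,7-dimethoxy-4-oxo-4H-chromen-6-yl}oxy)phenyl]propane-1,3-dione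
Conditions: 19 (1.5 equiv), LiN(SiMe3)2 (4.6 equiv), THF, −78 to −10 °C; then 17, −10 °C to rt; then AcOH
Reagents that add atoms: none
Why: Crossed Claisen condensation of doubly lithiated 19 with the non-enolisable methyl benzoate of 17 is driven by deprotonation of the diketone formed, and 17 offers no C–H that LiN(SiMe3)2 removes while its pyranone C2 is shielded by the aryl group, so the ester is the exposed electrophile.

Step 12
Reactants: 20 1-[2,4-bis(benzyloxy)-6-hydroxyphenyl]-3-[4-({2-[4-(benzyloxy)phenyl]-5,7-dimethoxy-4-oxo-4H-chromen-6-yl}oxy)phenyl]propane-1,3-dione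
Product: 21 5,7-bis(benzyloxy)-2-[4-({2-[4-(benzyloxy)phenyl]-5,7-dimethoxy-4-oxo-4H-chromen-6-yl}oxy)phenyl]-4H-chromen-4-one
Conditions: TsOH·H2O (cat.), PhMe, 90 °C
Reagents that add atoms: none
Why: The same acid-catalysed cyclodehydration as in step 9 closes the second pyranone through the only free phenol, and premature loss of the peri benzyl group would be harmless because it is removed in the next step anyway.

Step 13
Reactants: 21 5,7-bis(benzyloxy)-2-[4-({2-[4-(benzyloxy)phenyl]-5,7-dimethoxy-4-oxo-4H-chromen-6-yl}oxy)phenyl]-4H-chromen-4-one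
Product: 22 isocryptomerin, 5,7-dihydroxy-2-(4-{[5-hydroxy-2-(4-hydroxyphenyl)-7-methoxy-4-oxo-4H-chromen-6-yl]oxy}phenyl)-4H-chromen-4-one
Conditions: BCl3 (excess), C6HMe5, CH2Cl2, −78 °C to rt; then MeOH, H2O
Reagents that add atoms: none
Why: BCl3 cleaves the three aryl benzyl ethers at low temperature (pentamethylbenzene traps the benzyl cation and prevents C-benzylation of the phloroglucinol ring) and, on warming, the 5-methoxy group through chelation to the C4 carbonyl, whereas the 7-methoxy group, which has no chelating neighbour, and the diaryl ether are left alone.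

Compound list
1 | 2,6-dimethoxy-1,4-benzoquinone | COC1=CC(=O)C=C(OC)C1=O | starting material
2 | 2,6-dimethoxybenzene-1,4-diol | COc1cc(O)cc(OC)c1O | intermediate
3 | 4-(benzyloxy)-2,6-dimethoxyphenol | COc1cc(OCc2ccccc2)cc(OC)c1O | intermediate
4 | trichloroethylene | ClC=C(Cl)Cl | starting material
5 | dichloroacetylene | ClC#CCl | intermediate (not isolated)
6 | 5-(benzyloxy)-2-{[(E)-1,2-dichloroethenyl]oxy}-1,3-dimethoxybenzene | Cl/C=C(/Cl)Oc1c(OC)cc(OCc2ccccc2)cc1OC | intermediate
7 | 5-(benzyloxy)-2-[(chloroethynyl)oxy]-1,3-dimethoxybenzene | ClC#COc1c(OC)cc(OCc2ccccc2)cc1OC | intermediate (not isolated)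
8 | lithium [4-(benzyloxy)-2,6-dimethoxyphenoxy]acetylide | [Li]C#COc1c(OC)cc(OCc2ccccc2)cc1OC | intermediate (not isolated)
9 | 5-(benzyloxy)-2-(ethynyloxy)-1,3-dimethoxybenzene | C#COc1c(OC)cc(OCc2ccccc2)cc1OC | intermediate
10 | methyl coumalate (methyl 2-oxo-2H-pyran-5-carboxylate) | COC(=O)c1ccc(=O)oc1 | starting material
11 | methyl 5-[4-(benzyloxy)-2,6-dimethoxyphenoxy]-3-oxo-2-oxabicyclo[2.2.2]octa-5,7-diene-7-carboxylate (racemic, one enantiomer drawn) | O=C1O[C@@H]2C=C(Oc3c(OC)cc(OCc4ccccc4)cc3OC)[C@H]1C=C2C(=O)OC | intermediate (not isolated)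
12 | methyl 4-[4-(benzyloxy)-2,6-dimethoxyphenoxy]benzoate | COC(=O)c1ccc(Oc2c(OC)cc(OCc3ccccc3)cc2OC)cc1 | intermediate
13 | methyl 4-(4-hydroxy-2,6-dimethoxyphenoxy)benzoate | COC(=O)c1ccc(Oc2c(OC)cc(O)cc2OC)cc1 | intermediate
14 | methyl 4-(3-acetyl-4-hydroxy-2,6-dimethoxyphenoxy)benzoate | COC(=O)c1ccc(Oc2c(OC)cc(O)c(C(C)=O)c2OC)cc1 | intermediate
15 | 4-(benzyloxy)benzoyl chloride | O=C(Cl)c1ccc(OCc2ccccc2)cc1 | starting material
16 | methyl 4-(3-{3-[4-(benzyloxy)phenyl]-3-oxopropanoyl}-4-hydroxy-2,6-dimethoxyphenoxy)benzoate | COC(=O)c1ccc(Oc2c(OC)cc(O)c(C(=O)CC(=O)c3ccc(OCc4ccccc4)cc3)c2OC)cc1 | intermediate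
17 | methyl 4-({2-[4-(benzyloxy)phenyl]-5,7-dimethoxy-4-oxo-4H-chromen-6-yl}oxy)benzoate | COC(=O)c1ccc(Oc2c(OC)cc3oc(-c4ccc(OCc5ccccc5)cc4)cc(=O)c3c2OC)cc1 | intermediate
18 | 2',4',6'-trihydroxyacetophenone | CC(=O)c1c(O)cc(O)cc1O | starting material
19 | 1-[2,4-bis(benzyloxy)-6-hydroxyphenyl]ethan-1-one | CC(=O)c1c(O)cc(OCc2ccccc2)cc1OCc1ccccc1 | intermediate
20 | 1-[2,4-bis(benzyloxy)-6-hydroxyphenyl]-3-[4-({2-[4-(benzyloxy)phenyl]-5,7-dimethoxy-4-oxo-4H-chromen-6-yl}oxy)phenyl]propane-1,3-dione | O=C(CC(=O)c1ccc(Oc2c(OC)cc3oc(-c4ccc(OCc5ccccc5)cc4)cc(=O)c3c2OC)cc1)c1c(O)cc(OCc2ccccc2)cc1OCc1ccccc1 | intermediate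
21 | 5,7-bis(benzyloxy)-2-[4-({2-[4-(benzyloxy)phenyl]-5,7-dimethoxy-4-oxo-4H-chromen-6-yl}oxy)phenyl]-4H-chromen-4-one | COc1cc2oc(-c3ccc(OCc4ccccc4)cc3)cc(=O)c2c(OC)c1Oc1ccc(-c2cc(=O)c3c(OCc4ccccc4)cc(OCc4ccccc4)cc3o2)cc1 | intermediate
22 | isocryptomerin | COc1cc2oc(-c3ccc(O)cc3)cc(=O)c2c(O)c1Oc1ccc(-c2cc(=O)c3c(O)cc(O)cc3o2)cc1 | target

Total step count: 13. Longest linear sequence: 12 steps (steps 1 to 9 and 11 to 13, from quinone 1); step 10 is a one-step branch.

Steps most likely to fail

Step 5. The ynol ether may oligomerise or be hydrated faster than it adds to the pyrone, or the cycloaddition may stall with this aryl-substituted, less nucleophilic alkyne. The fallback sets out from phenol 3 and forms the diaryl ether by copper-catalysed Ullmann-type O-arylation with methyl 4-iodobenzoate (CuI, picolinic acid, K3PO4, DMSO, 90 °C), a system that tolerates di-ortho-substituted phenols and electron-poor aryl iodides. It gives 12 directly, so no new compound arises (F0) and the route is rejoined at 12.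

Step 11. The dianion may add to the pyranone of 17 and open it, or may fail to attack the electron-rich, deactivated benzoate. The fallback sets out from 17: saponification (LiOH, THF/H2O, rt) should give 4-({2-[4-(benzyloxy)phenyl]-5,7-dimethoxy-4-oxo-4H-chromen-6-yl}oxy)benzoic acid F1. Steglich esterification of F1 with phenol 19 (EDC·HCl, DMAP, CH2Cl2) should give 2-acetyl-3,5-bis(benzyloxy)phenyl 4-({2-[4-(benzyloxy)phenyl]-5,7-dimethoxy-4-oxo-4H-chromen-6-yl}oxy)benzoate F2. A classical Baker–Venkataraman acyl shift (powdered KOH, pyridine, 50 °C) then moves the aroyl group from oxygen to the acetyl carbon and returns to the route at 20.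

Step 13. Four ether cleavages in one flask may stop short when partly deprotected boron chelates precipitate, or forcing them may erode the 7-methoxy group. The fallback sets out from 21 and separates the two events: hydrogenolysis (H2, Pd/C, THF/MeOH, rt) removes the three benzyl groups to give 5,7-dihydroxy-2-(4-{[2-(4-hydroxyphenyl)-5,7-dimethoxy-4-oxo-4H-chromen-6-yl]oxy}phenyl)-4H-chromen-4-one F3. Chelation-controlled demethylation with AlCl3 in MeCN at 60 °C should then remove only the 5-methoxy group and give 22.

Further compounds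
F0 | step 5 | none | none
F1 | step 11 | 4-({2-[4-(benzyloxy)phenyl]-5,7-dimethoxy-4-oxo-4H-chromen-6-yl}oxy)benzoic acid | OC(=O)c1ccc(Oc2c(OC)cc3oc(-c4ccc(OCc5ccccc5)cc4)cc(=O)c3c2OC)cc1
F2 | step 11 | 2-acetyl-3,5-bis(benzyloxy)phenyl 4-({2-[4-(benzyloxy)phenyl]-5,7-dimethoxy-4-oxo-4H-chromen-6-yl}oxy)benzoate | CC(=O)c1c(OC(=O)c2ccc(Oc3c(OC)cc4oc(-c5ccc(OCc6ccccc6)cc5)cc(=O)c4c3OC)cc2)cc(OCc2ccccc2)cc1OCc1ccccc1
F3 | step 13 | 5,7-dihydroxy-2-(4-{[2-(4-hydroxyphenyl)-5,7-dimethoxy-4-oxo-4H-chromen-6-yl]oxy}phenyl)-4H-chromen-4-one | COc1cc2oc(-c3ccc(O)cc3)cc(=O)c2c(OC)c1Oc1ccc(-c2cc(=O)c3c(O)cc(O)cc3o2)cc1
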